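**Plan**
1. Retrosynthesis: after the protecting groups, the seven-membered ring C3a–C4–C5–C6–C7–C8–C8a (azulene numbering) is contracted by taking out C-7. Its C6(CH3)=C7–C8(O-acyl) unit, with C-8 next to the quaternary C-8a, is what a cyclopropyl-to-allyl cation opening of the dibromocarbene adduct of a 1-methylcyclohexene delivers.
2. The resulting trans-hydrindene is cut at C3–O (olefin hydration), at the ring B olefin (metathesis), at the C4 ester, and at the two C–C bonds on the ring-fusion carbons (conjugate addition, enolate allylation), back to a quinone monoketal.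
3. Forward: ring A as a six-membered ring from 4-methoxy-2-methylphenol, ring B by ring-closing metathesis, then one-carbon expansion of ring A with the isovalerate placed on C-8 in the same step, then deprotection.
4. Stereochemistry: C-3a by a ligand-controlled rhodium conjugate addition; C-8a by allylation anti to the C-3a group; C-4, C-3 and C-8 each by attack anti to the axial 8a-methyl group (hydride, O2 on a radical, carboxylic acid on the allyl cation).

Key step: step 13

Remark: 3 and 13 are taken as catalogue compounds; locants follow indene numbering for the bicyclo[4.3.0] intermediates and azulene numbering after the ring expansion.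

Step 1
Reactants: 1 4-methoxy-2-methylphenol
Product: 2 4,4-dimethoxy-2-methylcyclohexa-2,5-dien-1-one
Conditions: PhI(OAc)2, MeOH, 0 °C
Reagents that add atoms: methanol, CO
Why: Oxidative dearomatisation of a para-methoxyphenol in methanol gives the quinone monoketal by methanol capture at the methoxy-bearing carbon, and no stereocenter is formed.

Step 2
Reactants: 2 4,4-dimethoxy-2-methylcyclohexa-2,5-dien-1-one; 3 4,4,5,5-tetramethyl-2-(3-methylbut-1-en-2-yl)-1,3,2-dioxaborolane
Product: 4 (5R)-4,4-dimethoxy-2-methyl-5-(3-methylbut-1-en-2-yl)cyclohex-2-en-1-one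
Conditions: [RhCl(cod)]2 (cat.), (R)-BINAP, aq. KOH (0.5 equiv), dioxane, 40 °C
Reagents that add atoms: none
Why: Rhodium-catalysed asymmetric conjugate addition of an alkenylboron reagent (Hayashi–Miyaura reaction) should occur only at the unsubstituted enone of 2, and the chiral bisphosphine sets C-5 (sense taken from the cyclohex-2-enone model, where the (S)-ligand gives (S)-3-substituted cyclohexanones, so the (R)-ligand is chosen here).

Step 3
Reactants: 4 (5R)-4,4-dimethoxy-2-methyl-5-(3-methylbut-1-en-2-yl)cyclohex-2-en-1-one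
Product: 6 (5R,6S)-4,4-dimethoxy-2,6-dimethyl-5-(3-methylbut-1-en-2-yl)cyclohex-2-en-1-one (expected major trans isomer), via lithium dienolate 5 (not isolated)
Conditions: LiN(i-Pr)2, THF, −78 °C; MeI, −78 → −20 °C
Reagents that add atoms: iodomethane, CI
Why: Kinetic α′-deprotonation (C-6 is the only acidic site, C-4 being a ketal) and enolate methylation, expected mainly anti to the C-5 group; the C-6 configuration is erased in step 4.

Step 4
Reactants: 6 (5R,6S)-4,4-dimethoxy-2,6-dimethyl-5-(3-methylbut-1-en-2-yl)cyclohex-2-en-1-one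
Product: 8 (5S,6S)-4,4-dimethoxy-2,6-dimethyl-5-(3-methylbut-1-en-2-yl)-6-(prop-2-en-1-yl)cyclohex-2-en-1-one, via lithium enolate 7 (not isolated)
Conditions: LiN(i-Pr)2, THF/DMPU, −78 → 0 °C; allyl bromide
Reagents that add atoms: allyl bromide, C=CCBr
Why: Enolate alkylation, in which the tetrasubstituted lithium enolate should be allylated axially on the face opposite the pseudoaxial C-5 alkenyl group, setting the quaternary C-6 with allyl trans to the C-5 substituent and thereby the later trans ring fusion.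

Step 5
Reactants: 8 (5S,6S)-4,4-dimethoxy-2,6-dimethyl-5-(3-methylbut-1-en-2-yl)-6-(prop-2-en-1-yl)cyclohex-2-en-1-one
Product: 9 (3aS,7aS)-4,4-dimethoxy-6,7a-dimethyl-3-(propan-2-yl)-1,3a,4,7a-tetrahydro-7H-inden-7-one
Conditions: second-generation Grubbs catalyst (cat.), toluene, 80 °C
Reagents that add atoms: none
Why: Ring-closing metathesis between the allyl group and the 1,1-disubstituted olefin of the trans-diequatorial side chains should close the trisubstituted cyclopentene (ring B) with loss of ethene, while the electron-poor enone olefin stays out and no stereocenter changes.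

Step 6
Reactants: 9 (3aS,7aS)-4,4-dimethoxy-6,7a-dimethyl-3-(propan-2-yl)-1,3a,4,7a-tetrahydro-7H-inden-7-one
Product: 11 (3aS,7aS)-4,4-dimethoxy-6,7a-dimethyl-3-(propan-2-yl)-3a,4,5,7a-tetrahydro-1H-inden-7-yl trifluoromethanesulfonate, via lithium enolate 10 (not isolated)
Conditions: LiBH(s-Bu)3, THF, −78 °C; PhNTf2, −78 → 0 °C
Reagents that add atoms: N-phenylbis(trifluoromethanesulfonimide), O=S(=O)(N(c1ccccc1)S(=O)(=O)C(F)(F)F)C(F)(F)F
Why: Conjugate hydride addition to the β-unsubstituted enone (1,2-attack is blocked by the flanking quaternary carbon) gives one regio-defined enolate, which is trapped on oxygen as the enol triflate; this masks the future ring A olefin as an electron-poor group for steps 7 to 9.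

Step 7
Reactants: 11 (3aS,7aS)-4,4-dimethoxy-6,7a-dimethyl-3-(propan-2-yl)-3a,4,5,7a-tetrahydro-1H-inden-7-yl trifluoromethanesulfonate
Product: 12 (3aS,7aS)-6,7a-dimethyl-4-oxo-3-(propan-2-yl)-3a,4,5,7a-tetrahydro-1H-inden-7-yl trifluoromethanesulfonate
Conditions: oxalic acid (cat.), wet SiO2, CH2Cl2, rt
Reagents that add atoms: water, O
Why: Mild acid hydrolysis of the dimethyl ketal on wet silica, a method used to free β,γ-unsaturated ketones without double-bond migration, should leave the triflate, both olefins and C-3a untouched.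

Step 8
Reactants: 12 (3aS,7aS)-6,7a-dimethyl-4-oxo-3-(propan-2-yl)-3a,4,5,7a-tetrahydro-1H-inden-7-yl trifluoromethanesulfonate; 13 4-(acetyloxy)benzoyl chloride
Product: 15 [(3aS,4R,7aS)-6,7a-dimethyl-3-(propan-2-yl)-7-(trifluoromethanesulfonyloxy)-3a,4,5,7a-tetrahydro-1H-inden-4-yl] 4-(acetyloxy)benzoate, via lithium alkoxide 14 (not isolated)
Conditions: LiBH(s-Bu)3, THF, −78 °C; then 13, DMAP (cat.), −78 → 0 °C
Reagents that add atoms: none
Why: Ketone reduction with a bulky borohydride followed by in-situ O-acylation, in which the pseudoaxial 7a-methyl group blocks the α-face of C-4 in a 1,3-relationship (as the angular methyl does in 6-oxo steroids), so hydride should enter from the β-face and the new C-4 oxygen is α (4R), and the labile ketone is consumed at low temperature.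

Step 9
Reactants: 15 [(3aS,4R,7aS)-6,7a-dimethyl-3-(propan-2-yl)-7-(trifluoromethanesulfonyloxy)-3a,4,5,7a-tetrahydro-1H-inden-4-yl] 4-(acetyloxy)benzoate
Product: 16 [(3S,3aS,4R,7aS)-3-hydroxy-6,7a-dimethyl-3-(propan-2-yl)-7-(trifluoromethanesulfonyloxy)-2,3,3a,4,5,7a-hexahydro-1H-inden-4-yl] 4-(acetyloxy)benzoate
Conditions: Mn(dpm)3 (cat.), PhSiH3, O2 (1 atm), i-PrOH/CH2Cl2, 0 °C → rt
Reagents that add atoms: dioxygen, O=O
Why: Mukaiyama-type hydration by metal-hydride hydrogen atom transfer adds H to C-2 and gives the tertiary C-3 radical, which should be trapped by O2 on the β-face, away from the 7a-methyl group and the C-4 ester on the α-face, to set C-3 (OH β, isopropyl α), while the hindered electron-poor enol triflate olefin is left alone.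

Step 10
Reactants: 16 [(3S,3aS,4R,7aS)-3-hydroxy-6,7a-dimethyl-3-(propan-2-yl)-7-(trifluoromethanesulfonyloxy)-2,3,3a,4,5,7a-hexahydro-1H-inden-4-yl] 4-(acetyloxy)benzoate
Product: 17 [(3S,3aS,4R,7aR)-3-hydroxy-6,7a-dimethyl-3-(propan-2-yl)-2,3,3a,4,5,7a-hexahydro-1H-inden-4-yl] 4-(acetyloxy)benzoate
Conditions: Pd(PPh3)4 (cat.), LiCl, Bu3SnH, THF, 60 °C
Reagents that add atoms: none
Why: Palladium-catalysed hydrogenolysis of the enol triflate with a tin hydride (Stille-type reduction: oxidative addition, hydride transfer from tin, reductive elimination) under neutral conditions should unmask the C6=C7 olefin without touching esters or stereocenters.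

Step 11
Reactants: 17 [(3S,3aS,4R,7aR)-3-hydroxy-6,7a-dimethyl-3-(propan-2-yl)-2,3,3a,4,5,7a-hexahydro-1H-inden-4-yl] 4-(acetyloxy)benzoate
Product: 18 [(3S,3aS,4R,7aR)-6,7a-dimethyl-3-(propan-2-yl)-3-(trimethylsilyloxy)-2,3,3a,4,5,7a-hexahydro-1H-inden-4-yl] 4-(acetyloxy)benzoate
Conditions: TMSOTf, 2,6-lutidine, CH2Cl2, −78 → 0 °C
Reagents that add atoms: trimethylsilyl trifluoromethanesulfonate, C[Si](C)(C)OS(=O)(=O)C(F)(F)F
Why: Silylation of the hindered tertiary alcohol with a silyl triflate and a hindered base protects it from O–H insertion of the carbene in step 12, and no stereocenter changes.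

Step 12
Reactants: 18 [(3S,3aS,4R,7aR)-6,7a-dimethyl-3-(propan-2-yl)-3-(trimethylsilyloxy)-2,3,3a,4,5,7a-hexahydro-1H-inden-4-yl] 4-(acetyloxy)benzoate
Product: 19 dibromocarbene adduct of 18 across C6=C7 (cis-fused 6,7-dibromomethano bridge on the face opposite the 7a-methyl group)
Conditions: PhHgCBr3, benzene, 80 °C
Reagents that add atoms: phenyl(tribromomethyl)mercury, BrC(Br)(Br)[Hg]c1ccccc1
Why: [2+1] Cycloaddition of dibromocarbene, released thermally under neutral conditions that spare both esters and the silyl ether, to the only olefin from the face opposite the 7a-methyl group (the two cyclopropane stereocenters are lost again in step 13).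

Step 13
Reactants: 19 dibromocarbene adduct of 18; 20 3-methylbutanoic acid
Product: 21 [(3S,3aS,4R,8S,8aS)-7-bromo-6,8a-dimethyl-8-(3-methylbutanoyloxy)-3-(propan-2-yl)-3-(trimethylsilyloxy)-1,2,3,3a,4,5,8,8a-octahydroazulen-4-yl] 4-(acetyloxy)benzoate
Conditions: AgOTf, 2,6-di-tert-butyl-4-methylpyridine, CH2Cl2, −20 °C → rt, dark
Reagents that add atoms: none
Why: AgOTf abstracts the bromide lying over ring A while the C6–C7 cyclopropane bond of 19 (indene numbering) opens in a disrotatory two-electron electrocyclic process, so the carbene carbon ends up between the two former olefin carbons and the six-membered ring becomes a seven-membered 2-bromoallyl cation spanning C-6, C-7 and C-8 (azulene numbering). The closest known reaction type is the silver-assisted solvolytic ring expansion of 7,7-dibromobicyclo[4.1.0]heptanes to 2-bromocyclohept-2-enyl acetates with AgOAc in acetic acid, run here with isovaleric acid as the carboxylic acid. No ring is closed: the seven-membered ring arises by fission of the ring-fusion σ-bond of the bicyclo[4.1.0] unit, and the cation is trapped intermolecularly. The only new stereocenter, C-8, is controlled by the axial 8a-methyl group, which shields the α-face of the planar cation so that the acid should add anti to it. The step needs capture at the secondary terminus C-8 and not at the tertiary C-6: attack at C-8 gives the tetrasubstituted bromoalkene, and a tertiary ester formed at C-6 should re-ionise under AgOTf and be funnelled to the same product. The C-4 oxygen is tied up as a benzoate and cannot bridge to C-8, and the hindered pyridine keeps the medium from turning strongly acidic.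

Step 14
Reactants: 21 [(3S,3aS,4R,8S,8aS)-7-bromo-6,8a-dimethyl-8-(3-methylbutanoyloxy)-3-(propan-2-yl)-3-(trimethylsilyloxy)-1,2,3,3a,4,5,8,8a-octahydroazulen-4-yl] 4-(acetyloxy)benzoate
Product: 22 [(3S,3aS,4R,8R,8aS)-6,8a-dimethyl-8-(3-methylbutanoyloxy)-3-(propan-2-yl)-3-(trimethylsilyloxy)-1,2,3,3a,4,5,8,8a-octahydroazulen-4-yl] 4-(acetyloxy)benzoate
Conditions: Bu3SnH, AIBN (cat.), benzene, 80 °C
Reagents that add atoms: none
Why: Radical chain hydrodebromination, in which bromine abstraction gives a σ-vinyl radical that should take hydrogen from the tin hydride faster than it can rearrange, so the C6=C7 olefin position and all stereocenters are kept.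

Step 15
Reactants: 22 [(3S,3aS,4R,8R,8aS)-6,8a-dimethyl-8-(3-methylbutanoyloxy)-3-(propan-2-yl)-3-(trimethylsilyloxy)-1,2,3,3a,4,5,8,8a-octahydroazulen-4-yl] 4-(acetyloxy)benzoate
Product: 23 [(3S,3aS,4R,8R,8aS)-3-hydroxy-6,8a-dimethyl-8-(3-methylbutanoyloxy)-3-(propan-2-yl)-1,2,3,3a,4,5,8,8a-octahydroazulen-4-yl] 4-hydroxybenzoate (target, CNP0086724.4)
Conditions: K2CO3 (0.3 equiv), MeOH, 0 °C → rt
Reagents that add atoms: none
Why: Base-catalysed methanolysis should remove the phenolic acetate (far more labile than the two hindered secondary esters, and the phenoxide formed deactivates the benzoate) and the trimethylsilyl ether in one operation.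

**Compound list**
1 | 4-methoxy-2-methylphenol | COc1ccc(O)c(C)c1 | starting material
2 | 4,4-dimethoxy-2-methylcyclohexa-2,5-dien-1-one | CC1=CC(OC)(OC)C=CC1=O | intermediate
3 | 4,4,5,5-tetramethyl-2-(3-methylbut-1-en-2-yl)-1,3,2-dioxaborolane | CC(C)C(=C)B1OC(C)(C)C(C)(C)O1 | starting material
4 | (5R)-4,4-dimethoxy-2-methyl-5-(3-methylbut-1-en-2-yl)cyclohex-2-en-1-one | CC1=CC(OC)(OC)[C@@H](C(=C)C(C)C)CC1=O | intermediate
5 | lithium dienolate of 4 (deprotonated at C-6) | CC1=CC(OC)(OC)[C@@H](C(=C)C(C)C)C=C1[O-].[Li+] | intermediate (not isolated)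
6 | (5R,6S)-4,4-dimethoxy-2,6-dimethyl-5-(3-methylbut-1-en-2-yl)cyclohex-2-en-1-one | CC1=CC(OC)(OC)[C@@H](C(=C)C(C)C)[C@H](C)C1=O | intermediate
7 | lithium enolate of 6 (C-6 enolate) | CC1=CC(OC)(OC)[C@@H](C(=C)C(C)C)C(C)=C1[O-].[Li+] | intermediate (not isolated)
8 | (5S,6S)-4,4-dimethoxy-2,6-dimethyl-5-(3-methylbut-1-en-2-yl)-6-(prop-2-en-1-yl)cyclohex-2-en-1-one | CC1=CC(OC)(OC)[C@@H](C(=C)C(C)C)[C@](C)(CC=C)C1=O | intermediate
9 | (3aS,7aS)-4,4-dimethoxy-6,7a-dimethyl-3-(propan-2-yl)-1,3a,4,7a-tetrahydro-7H-inden-7-one | CC1=CC(OC)(OC)[C@H]2C(C(C)C)=CC[C@]2(C)C1=O | intermediate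
10 | lithium (3aS,7aS)-4,4-dimethoxy-6,7a-dimethyl-3-(propan-2-yl)-3a,4,5,7a-tetrahydro-1H-inden-7-olate | CC1=C([O-])[C@@]2(C)CC=C(C(C)C)[C@@H]2C(OC)(OC)C1.[Li+] | intermediate (not isolated)
11 | (3aS,7aS)-4,4-dimethoxy-6,7a-dimethyl-3-(propan-2-yl)-3a,4,5,7a-tetrahydro-1H-inden-7-yl trifluoromethanesulfonate | CC1=C(OS(=O)(=O)C(F)(F)F)[C@@]2(C)CC=C(C(C)C)[C@@H]2C(OC)(OC)C1 | intermediate
12 | (3aS,7aS)-6,7a-dimethyl-4-oxo-3-(propan-2-yl)-3a,4,5,7a-tetrahydro-1H-inden-7-yl trifluoromethanesulfonate | CC1=C(OS(=O)(=O)C(F)(F)F)[C@@]2(C)CC=C(C(C)C)[C@@H]2C(=O)C1 | intermediate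
13 | 4-(acetyloxy)benzoyl chloride | CC(=O)Oc1ccc(cc1)C(Cl)=O | starting material
14 | lithium (3aS,4R,7aS)-6,7a-dimethyl-3-(propan-2-yl)-7-(trifluoromethanesulfonyloxy)-3a,4,5,7a-tetrahydro-1H-inden-4-olate | CC1=C(OS(=O)(=O)C(F)(F)F)[C@@]2(C)CC=C(C(C)C)[C@@H]2[C@H]([O-])C1.[Li+] | intermediate (not isolated)
15 | [(3aS,4R,7aS)-6,7a-dimethyl-3-(propan-2-yl)-7-(trifluoromethanesulfonyloxy)-3a,4,5,7a-tetrahydro-1H-inden-4-yl] 4-(acetyloxy)benzoate | CC1=C(OS(=O)(=O)C(F)(F)F)[C@@]2(C)CC=C(C(C)C)[C@@H]2[C@H](OC(=O)c2ccc(OC(C)=O)cc2)C1 | intermediate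
16 | [(3S,3aS,4R,7aS)-3-hydroxy-6,7a-dimethyl-3-(propan-2-yl)-7-(trifluoromethanesulfonyloxy)-2,3,3a,4,5,7a-hexahydro-1H-inden-4-yl] 4-(acetyloxy)benzoate | CC1=C(OS(=O)(=O)C(F)(F)F)[C@@]2(C)CC[C@](O)(C(C)C)[C@@H]2[C@H](OC(=O)c2ccc(OC(C)=O)cc2)C1 | intermediate
17 | [(3S,3aS,4R,7aR)-3-hydroxy-6,7a-dimethyl-3-(propan-2-yl)-2,3,3a,4,5,7a-hexahydro-1H-inden-4-yl] 4-(acetyloxy)benzoate | CC1=C[C@@]2(C)CC[C@](O)(C(C)C)[C@@H]2[C@H](OC(=O)c2ccc(OC(C)=O)cc2)C1 | intermediate
18 | [(3S,3aS,4R,7aR)-6,7a-dimethyl-3-(propan-2-yl)-3-(trimethylsilyloxy)-2,3,3a,4,5,7a-hexahydro-1H-inden-4-yl] 4-(acetyloxy)benzoate | CC1=C[C@@]2(C)CC[C@](O[Si](C)(C)C)(C(C)C)[C@@H]2[C@H](OC(=O)c2ccc(OC(C)=O)cc2)C1 | intermediate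
19 | dibromocarbene adduct of 18 across C6=C7 (cis-fused dibromocyclopropane on the face opposite the 7a-methyl group) | C[C@]13C(Br)(Br)[C@H]1[C@@]2(C)CC[C@](O[Si](C)(C)C)(C(C)C)[C@@H]2[C@H](OC(=O)c2ccc(OC(C)=O)cc2)C3 | intermediate
20 | 3-methylbutanoic acid (isovaleric acid) | CC(C)CC(O)=O | starting material
21 | [(3S,3aS,4R,8S,8aS)-7-bromo-6,8a-dimethyl-8-(3-methylbutanoyloxy)-3-(propan-2-yl)-3-(trimethylsilyloxy)-1,2,3,3a,4,5,8,8a-octahydroazulen-4-yl] 4-(acetyloxy)benzoate | CC1=C(Br)[C@@H](OC(=O)CC(C)C)[C@@]2(C)CC[C@](O[Si](C)(C)C)(C(C)C)[C@@H]2[C@H](OC(=O)c2ccc(OC(C)=O)cc2)C1 | intermediate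
22 | [(3S,3aS,4R,8R,8aS)-6,8a-dimethyl-8-(3-methylbutanoyloxy)-3-(propan-2-yl)-3-(trimethylsilyloxy)-1,2,3,3a,4,5,8,8a-octahydroazulen-4-yl] 4-(acetyloxy)benzoate | CC1=C[C@@H](OC(=O)CC(C)C)[C@@]2(C)CC[C@](O[Si](C)(C)C)(C(C)C)[C@@H]2[C@H](OC(=O)c2ccc(OC(C)=O)cc2)C1 | intermediate
23 | [(3S,3aS,4R,8R,8aS)-3-hydroxy-6,8a-dimethyl-8-(3-methylbutanoyloxy)-3-(propan-2-yl)-1,2,3,3a,4,5,8,8a-octahydroazulen-4-yl] 4-hydroxybenzoate | CC1=C[C@@H](OC(=O)CC(C)C)[C@@]2(C)CC[C@](O)(C(C)C)[C@@H]2[C@H](OC(=O)c2ccc(O)cc2)C1 | target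

**Step count and risks**
Total step count: 15. Longest linear sequence: 15 (fully linear from 1).

Steps most likely to fail:

Step 13. The allyl cation may be captured at the tertiary terminus or lose a proton to bromodienes, and facial selectivity at C-8 may erode if the secondary ester re-ionises. Fallback, from 19 back to 21: 19 is opened with AgClO4 and CaCO3 in aqueous acetone to the 7-bromo-8-hydroxy compound as a C-8 epimer mixture F1. Pyridinium chlorochromate (C5H5NH[CrO3Cl]) with NaOAc oxidises it, and transposes any tertiary regioisomer, to the 7-bromo-8-oxo enone F2. NaBH4 with CeCl3·7H2O (Luche reduction) should deliver hydride anti to the 8a-methyl group to give the (8R)-alcohol F3. A Mitsunobu esterification with PPh3, DIAD and 20 then inverts C-8 and gives 21.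

Step 9. Hydrogen atom transfer may also reach the enol triflate olefin, or oxygen may trap the tertiary radical on the wrong face. Fallback, from 12 back to 17: epoxidation of 12 with mCPBA and NaHCO3 on the face opposite the 7a-methyl group gives the 2,3-epoxy ketone F4. Pd(PPh3)4, LiCl and Bu3SnH remove the triflate to give the epoxy ketone olefin F5. LiBHEt3 reduces the ketone from the β-face and opens the epoxide at the secondary C-2 to give the 3,4-diol F6. Acylation of the secondary hydroxyl with 13 (Et3N, DMAP) gives 17.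

Step 8. The β,γ-double bond of ketone 12 may migrate into conjugation, or C-3a may epimerise, before reduction, and hydride delivery may lack full facial control. Fallback, from 11 back to 16: the hydration conditions of step 9 are applied first to 11 to give the tertiary alcohol ketal F7. Deketalisation (oxalic acid, wet SiO2) gives the β-hydroxy ketone F8, which no longer carries a β,γ-olefin. Me4NBH(OAc)3 in MeCN/AcOH delivers hydride intramolecularly from the C-3 hydroxyl (Evans–Saksena reduction) to give the anti-1,3-diol F9. Acylation of the secondary hydroxyl with 13 (Et3N, DMAP) gives 16.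

**Further compounds**
F1 | step 13 | [(3S,3aS,4R,8aS)-7-bromo-8-hydroxy-6,8a-dimethyl-3-(propan-2-yl)-3-(trimethylsilyloxy)-1,2,3,3a,4,5,8,8a-octahydroazulen-4-yl] 4-(acetyloxy)benzoate, C-8 epimer mixture | CC1=C(Br)C(O)[C@@]2(C)CC[C@](O[Si](C)(C)C)(C(C)C)[C@@H]2[C@H](OC(=O)c2ccc(OC(C)=O)cc2)C1
F2 | step 13 | [(3S,3aS,4R,8aS)-7-bromo-6,8a-dimethyl-8-oxo-3-(propan-2-yl)-3-(trimethylsilyloxy)-1,2,3,3a,4,5,8,8a-octahydroazulen-4-yl] 4-(acetyloxy)benzoate | CC1=C(Br)C(=O)[C@@]2(C)CC[C@](O[Si](C)(C)C)(C(C)C)[C@@H]2[C@H](OC(=O)c2ccc(OC(C)=O)cc2)C1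
F3 | step 13 | [(3S,3aS,4R,8R,8aS)-7-bromo-8-hydroxy-6,8a-dimethyl-3-(propan-2-yl)-3-(trimethylsilyloxy)-1,2,3,3a,4,5,8,8a-octahydroazulen-4-yl] 4-(acetyloxy)benzoate | CC1=C(Br)[C@H](O)[C@@]2(C)CC[C@](O[Si](C)(C)C)(C(C)C)[C@@H]2[C@H](OC(=O)c2ccc(OC(C)=O)cc2)C1
F4 | step 9 | 2,3-epoxide of 12 (epoxide oxygen on the face of H-3a, opposite the 7a-methyl group) | CC1=C(OS(=O)(=O)C(F)(F)F)[C@@]2(C)C[C@H]3O[C@@]3(C(C)C)[C@@H]2C(=O)C1
F5 | step 9 | 2,3-epoxy-6,7a-dimethyl-3-(propan-2-yl)-hexahydroinden-4-one with the C6=C7 olefin (F4 without the triflate group) | CC1=C[C@@]2(C)C[C@H]3O[C@@]3(C(C)C)[C@@H]2C(=O)C1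
F6 | step 9 | (3S,3aS,4R,7aR)-6,7a-dimethyl-3-(propan-2-yl)-2,3,3a,4,5,7a-hexahydro-1H-indene-3,4-diol | CC1=C[C@@]2(C)CC[C@](O)(C(C)C)[C@@H]2[C@H](O)C1
F7 | step 8 | (3S,3aR,7aS)-3-hydroxy-4,4-dimethoxy-6,7a-dimethyl-3-(propan-2-yl)-2,3,3a,4,5,7a-hexahydro-1H-inden-7-yl trifluoromethanesulfonate | CC1=C(OS(=O)(=O)C(F)(F)F)[C@@]2(C)CC[C@](O)(C(C)C)[C@@H]2C(OC)(OC)C1
F8 | step 8 | (3S,3aR,7aS)-3-hydroxy-6,7a-dimethyl-4-oxo-3-(propan-2-yl)-2,3,3a,4,5,7a-hexahydro-1H-inden-7-yl trifluoromethanesulfonate | CC1=C(OS(=O)(=O)C(F)(F)F)[C@@]2(C)CC[C@](O)(C(C)C)[C@@H]2C(=O)C1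
F9 | step 8 | (3S,3aS,4R,7aS)-3,4-dihydroxy-6,7a-dimethyl-3-(propan-2-yl)-2,3,3a,4,5,7a-hexahydro-1H-inden-7-yl trifluoromethanesulfonate | CC1=C(OS(=O)(=O)C(F)(F)F)[C@@]2(C)CC[C@](O)(C(C)C)[C@@H]2[C@H](O)C1
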